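**Plan** (1-benzoxepine numbering of the target)

1. Cuts: C–Br of the CH2Br group (from CH2OH), C3=C4 (ring-closing metathesis), O1–C2 (allylic etherification of a tertiary alcohol), C4–C5 (one-carbon homologation of a C5 carbonyl), then C5a–C9a together with C6–C7 in one [4+2] event.
2. Enabling feature: in ring A (C5a–C6–C7–C8–C9–C9a) these two bonds join a two-carbon unit C5a–C6 (gem-dimethyl on C6, C5 on C5a) to a four-carbon unit C7–C8–C9–C9a (Br on C7, O and CH3 on C9a). This is the retron of a 1-oxy-4-bromodiene plus a β,β-dimethylacryloyl dienophile; C5 and O1 are cis on the ring fusion, so the carboxyl carbon C5 and the dienol oxygen can be tied by a temporary silylene.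
3. Forward: bromo ketone → silylene-tethered triene → intramolecular Diels–Alder (ring A with its three stereocentres) → alkene reduction, tether opened to a lactol, C5 extended to an allyl group → ether at O1 → metathesis closes ring B → CH2OH to CH2Br.
4. Stereochemistry: C5a/C9a cis from the tether on the inner (Z) oxygen of the diene; C7 from the (E)-bromoalkene (Br cis to CH3-9a); C2 from the chiral palladium catalyst. Ring A is racemic until that etherification, where the two diastereomers are separated.

Key step: step 3

Remark on the chemistry: read from the SMILES, the target is cis-fused (H-5a and CH3-9a cis), with Br-7 and the CH2Br group both cis to CH3-9a; compounds 8–14 are racemic and are named and drawn as the enantiomer that is carried on.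

**Step 1**
Reactants: 1 pent-4-yn-2-ol (racemic)
Product: 3 (E)-5-bromopent-4-en-2-ol, via alkenylzirconocene 2 (not isolated)
Conditions: Cp2Zr(H)Cl (2.2 equiv), THF, rt; then NBS, 0 °C
Reagents that add atoms: N-bromosuccinimide, O=C1CCC(=O)N1Br
Why: Hydrozirconation–bromination: once the hydroxyl group has consumed one equivalent of hydride, syn addition of Zr–H puts the metal on the terminal carbon and bromodemetalation with retention should give only the (E)-bromoalkene.

**Step 2**
Reactants: 3 (E)-5-bromopent-4-en-2-ol
Product: 4 (E)-5-bromopent-4-en-2-one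
Conditions: Dess–Martin periodinane, CH2Cl2, 0 °C to rt
Reagents that add atoms: none
Why: Dess–Martin oxidation of the secondary alcohol under near-neutral conditions should leave the β,γ-double bond unconjugated and its E geometry intact.

**Step 3**
Reactants: 4 (E)-5-bromopent-4-en-2-one; 5 3-methylbut-2-enoic acid
Product: 8 rac-(4aR,6S,8aS)-6-bromo-2,2-di-tert-butyl-5,5,8a-trimethyl-4a,5,6,8a-tetrahydro-4H-1,3,2-benzodioxasilin-4-one, via dienyloxysilyl triflate 6 (not isolated), via silylene-tethered triene 7 (not isolated)
Conditions: tBu2Si(OTf)2 (1.0 equiv), Et3N, CH2Cl2, −78 to 0 °C; then 5, Et3N, 0 °C to rt; filtration; PhMe (0.01 M), BHT, 140 °C, sealed tube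
Reagents that add atoms: di-tert-butylsilyl bis(trifluoromethanesulfonate), CC(C)(C)[Si](OS(=O)(=O)C(F)(F)F)(OS(=O)(=O)C(F)(F)F)C(C)(C)C
Why: Proposed new method: soft enolisation at the doubly activated CH2 of 4 gives the (2Z,4E)-dienyl silyl ether (the E-enol isomer suffers A1,3 strain), the carboxylate takes the second silicon valence, and on heating the electron-rich dienol ether and the β,β-dimethylacryloyl unit should combine in a concerted, asynchronous intramolecular [4+2] cycloaddition that forms C4a–C8a and C5–C6 (C5a–C9a and C6–C7 of the target) in one event, the brominated diene terminus bonding in advance to the β-carbon. The closest known reaction types are the thermal intramolecular Diels–Alder reactions of silaketal-tethered and of ester-tethered trienes; a tether that joins an enol oxygen to a carboxyl group through silicon has not been used in this way. The cyclohexene is closed by the cycloaddition itself and the six-membered dioxasilinanone by the tether, as a fused ring in which the tether links a diene terminus to the adjacent dienophile carbon. Since the tether oxygen occupies the inner (Z) position of the diene terminus, only a cis-fused adduct can form, which places the carbonyl carbon on C4a cis to the oxygen on C8a. The bromine on the outer (E) position of the other terminus is carried over suprafacially and ends cis to the outer methyl group on C8a, which sets C6. The tether fixes the regiochemistry, high dilution suppresses intermolecular reaction, and the adduct is racemic because no stereocentre or chiral reagent is present.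

**Step 4**
Reactants: 8 cycloadduct
Product: 9 rac-(4aR,6S,8aS)-6-bromo-2,2-di-tert-butyl-5,5,8a-trimethylhexahydro-4H-1,3,2-benzodioxasilin-4-one
Conditions: 2-nitrobenzenesulfonohydrazide (excess), Et3N, CH2Cl2, rt
Reagents that add atoms: none
Why: Diimide reduction: concerted syn transfer of H2 to the cis-disubstituted ring alkene (no new stereocentre) should spare the allylic C–Br bond and the acyloxysilane, which catalytic hydrogenation would endanger.

**Step 5**
Reactants: 9 saturated cyclic silyl ester
Product: 10 rac-(4aR,6S,8aS)-6-bromo-2,2-di-tert-butyl-5,5,8a-trimethylhexahydro-4H-1,3,2-benzodioxasilin-4-ol (both C4 epimers)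
Conditions: iBu2AlH (1.2 equiv), CH2Cl2, −78 °C; aq. potassium sodium tartrate
Reagents that add atoms: none
Why: Partial reduction of the lactone-like cyclic silyl ester, as in a lactone-to-lactol reduction, should stop at the tetrahedral aluminate at low temperature and give the cyclic hemiacetal, whose new carbinol configuration is of no consequence.

**Step 6**
Reactants: 10 cyclic silyl hemiacetal
Product: 11 di-tert-butyl{[rac-(1S,2R,4S)-4-bromo-2-(2-methoxyethenyl)-1,3,3-trimethylcyclohexyl]oxy}silanol (E/Z mixture)
Conditions: Ph3P(CH2OMe)Cl, KN(SiMe3)2 (3 equiv each), THF, −78 to 0 °C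
Reagents that add atoms: (methoxymethyl)triphenylphosphonium chloride, COC[P+](c1ccccc1)(c1ccccc1)c1ccccc1.[Cl-]
Why: Wittig alkoxymethylenation: the base opens the hemiacetal to aldehyde and silanolate, and the small non-stabilised ylide should add to the hindered carbonyl faster than the α-hydrogen is removed, giving the enol ether with the tertiary oxygen still silylated.

**Step 7**
Reactants: 11 enol ether
Product: 13 rac-(3aR,5S,7aS)-5-bromo-4,4,7a-trimethyloctahydro-1-benzofuran-2-ol (both anomers), via hydroxy aldehyde 12 (not isolated)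
Conditions: aq. HF, MeCN, 0 °C to rt
Reagents that add atoms: water, O
Why: Acidic hydrolysis of the enol ether and fluoride cleavage of the hindered silyl ether release an aldehyde and a tertiary alcohol that are cis on the ring and should close at once to the cis-fused five-membered lactol.

**Step 8**
Reactants: 13 lactol
Product: 14 rac-(1S,2R,4S)-4-bromo-1,3,3-trimethyl-2-(prop-2-en-1-yl)cyclohexan-1-ol
Conditions: Ph3PCH3Br, KOtBu (3 equiv each), THF, 0 °C to rt
Reagents that add atoms: methyltriphenylphosphonium bromide, C[P+](c1ccccc1)(c1ccccc1)c1ccccc1.[Br-]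
Why: Wittig methylenation of a lactol through its open hydroxy aldehyde form should give the allyl group and free the tertiary alcohol without touching a stereocentre.

**Step 9**
Reactants: 15 2-methylprop-2-enal (methacrolein)
Product: 16 rac-2-(prop-1-en-2-yl)oxirane
Conditions: Me3SI, NaH, DMSO/THF, 0 °C; distillation
Reagents that add atoms: trimethylsulfonium iodide, C[S+](C)C.[I-]
Why: Corey–Chaykovsky epoxidation: the unstabilised sulfonium ylide adds 1,2 to the enal and ring closure gives the vinyl oxirane, which may be racemic because the next step is stereoconvergent at this carbon.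

**Step 10**
Reactants: 14 allyl tertiary alcohol; 16 rac-2-(prop-1-en-2-yl)oxirane
Product: 17 (2R)-2-{[(1S,2R,4S)-4-bromo-1,3,3-trimethyl-2-(prop-2-en-1-yl)cyclohexyl]oxy}-3-methylbut-3-en-1-ol
Conditions: Pd2(dba)3·CHCl3 (cat.), (S,S)-N,N'-cyclohexane-1,2-diylbis[2-(diphenylphosphanyl)benzamide] (cat.), Et3B (1 equiv), CH2Cl2, rt; chromatography
Reagents that add atoms: none
Why: Proposed new method: zerovalent palladium should ionise the vinyl oxirane to a π-allyl palladium alkoxide whose diastereomeric forms interconvert, boron binds this alkoxide together with the tertiary alcohol and delivers that oxygen to the nearer allyl terminus, so the branched ether forms with the new carbinol configuration fixed by the chiral ligand (the (S,S) ligand is chosen for R by analogy with simple alcohols, the antipode being used should the sense prove opposite) and not by the racemic partners; each enantiomer of 14 therefore gives one diastereomer and chromatographic separation delivers 17 as a single enantiomer; the closest known reaction type is the palladium- and trialkylborane-catalysed dynamic kinetic asymmetric addition of primary alcohols to vinyl oxiranes, which has not been shown for a tertiary alcohol.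

**Step 11**
Reactants: 17 diene ether
Product: 18 [(2R,5aR,7S,9aS)-7-bromo-3,6,6,9a-tetramethyl-2,5,5a,6,7,8,9,9a-octahydro-1-benzoxepin-2-yl]methanol
Conditions: second-generation Grubbs catalyst (5 mol %), CH2Cl2, 40 °C
Reagents that add atoms: none
Why: Ring-closing metathesis between the allyl and the 1,1-disubstituted isopropenyl group should close the seven-membered ring with loss of ethene; only the (Z)-trisubstituted ring alkene is possible and no stereocentre is touched.

**Step 12**
Reactants: 18 oxepene alcohol
Product: 19 (2R,5aR,7S,9aS)-7-bromo-2-(bromomethyl)-3,6,6,9a-tetramethyl-2,5,5a,6,7,8,9,9a-octahydro-1-benzoxepine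
Conditions: CBr4, PPh3, CH2Cl2, 0 °C
Reagents that add atoms: carbon tetrabromide, BrC(Br)(Br)Br
Why: Appel reaction: SN2 displacement at the primary carbon of the alkoxyphosphonium ion should give the bromomethyl group without affecting C2 or the hindered secondary bromide.

**Compound list**

1 | pent-4-yn-2-ol (racemic) | CC(O)CC#C | starting material
2 | (E)-alkenylzirconocene chloride of 1 (oxygen bound to a second zirconocene chloride) | CC(O[Zr](Cl)(C1C=CC=C1)C1C=CC=C1)C/C=C/[Zr](Cl)(C1C=CC=C1)C1C=CC=C1 | intermediate
3 | (E)-5-bromopent-4-en-2-ol (racemic) | CC(O)C/C=C/Br | intermediate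
4 | (E)-5-bromopent-4-en-2-one | CC(=O)C/C=C/Br | intermediate
5 | 3-methylbut-2-enoic acid | CC(C)=CC(=O)O | starting material
6 | {[(2Z,4E)-5-bromopenta-2,4-dien-2-yl]oxy}di-tert-butylsilyl trifluoromethanesulfonate | CC(C)(C)[Si](OS(=O)(=O)C(F)(F)F)(O/C(C)=C\C=C\Br)C(C)(C)C | intermediate
7 | {[(2Z,4E)-5-bromopenta-2,4-dien-2-yl]oxy}di-tert-butylsilyl 3-methylbut-2-enoate | CC(C)=CC(=O)O[Si](C(C)(C)C)(C(C)(C)C)O/C(C)=C\C=C\Br | intermediate
8 | rac-(4aR,6S,8aS)-6-bromo-2,2-di-tert-butyl-5,5,8a-trimethyl-4a,5,6,8a-tetrahydro-4H-1,3,2-benzodioxasilin-4-one (cis-fused; Br cis to CH3-8a, trans to the carbonyl) | CC1(C)[C@@H](Br)C=C[C@]2(C)O[Si](C(C)(C)C)(C(C)(C)C)OC(=O)[C@H]12 | intermediate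
9 | rac-(4aR,6S,8aS)-6-bromo-2,2-di-tert-butyl-5,5,8a-trimethylhexahydro-4H-1,3,2-benzodioxasilin-4-one | CC1(C)[C@@H](Br)CC[C@]2(C)O[Si](C(C)(C)C)(C(C)(C)C)OC(=O)[C@H]12 | intermediate
10 | rac-(4aR,6S,8aS)-6-bromo-2,2-di-tert-butyl-5,5,8a-trimethylhexahydro-4H-1,3,2-benzodioxasilin-4-ol (both C4 epimers) | CC1(C)[C@@H](Br)CC[C@]2(C)O[Si](C(C)(C)C)(C(C)(C)C)OC(O)[C@H]12 | intermediate
11 | di-tert-butyl{[rac-(1S,2R,4S)-4-bromo-2-(2-methoxyethenyl)-1,3,3-trimethylcyclohexyl]oxy}silanol (E/Z mixture) | COC=C[C@@H]1C(C)(C)[C@@H](Br)CC[C@]1(C)O[Si](O)(C(C)(C)C)C(C)(C)C | intermediate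
12 | rac-2-[(1R,3S,6S)-3-bromo-6-hydroxy-2,2,6-trimethylcyclohexyl]acetaldehyde | O=CC[C@@H]1C(C)(C)[C@@H](Br)CC[C@]1(C)O | intermediate
13 | rac-(3aR,5S,7aS)-5-bromo-4,4,7a-trimethyloctahydro-1-benzofuran-2-ol (both anomers) | OC1C[C@@H]2C(C)(C)[C@@H](Br)CC[C@]2(C)O1 | intermediate
14 | rac-(1S,2R,4S)-4-bromo-1,3,3-trimethyl-2-(prop-2-en-1-yl)cyclohexan-1-ol | C=CC[C@@H]1C(C)(C)[C@@H](Br)CC[C@]1(C)O | intermediate
15 | 2-methylprop-2-enal | CC(=C)C=O | starting material
16 | rac-2-(prop-1-en-2-yl)oxirane | CC(=C)C1CO1 | intermediate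
17 | (2R)-2-{[(1S,2R,4S)-4-bromo-1,3,3-trimethyl-2-(prop-2-en-1-yl)cyclohexyl]oxy}-3-methylbut-3-en-1-ol | C=CC[C@@H]1C(C)(C)[C@@H](Br)CC[C@]1(C)O[C@@H](CO)C(C)=C | intermediate
18 | [(2R,5aR,7S,9aS)-7-bromo-3,6,6,9a-tetramethyl-2,5,5a,6,7,8,9,9a-octahydro-1-benzoxepin-2-yl]methanol | CC1=CC[C@@H]2C(C)(C)[C@@H](Br)CC[C@]2(C)O[C@H]1CO | intermediate
19 | (2R,5aR,7S,9aS)-7-bromo-2-(bromomethyl)-3,6,6,9a-tetramethyl-2,5,5a,6,7,8,9,9a-octahydro-1-benzoxepine | CC1=CC[C@@H]2C(C)(C)[C@@H](Br)CC[C@]2(C)O[C@H]1CBr | target

**Totals**

Total step count: 12. Longest linear sequence: 11 steps (steps 1–8 and 10–12).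

**Steps most likely to fail**

1. Step 3 (Proposed new method). The doubly congested cycloaddition may be slower than thermal ionisation and allylic transposition of the bromide in the adduct or than loss of the moisture-sensitive tether; any E-enol ether cannot cyclise to the required isomer. Fallback (known chemistry, untethered and intermolecular), setting out from 4 and returning at 13: 4 is silylated (tBuMe2SiOTf, Et3N) to tert-butyl{[(2Z,4E)-5-bromopenta-2,4-dien-2-yl]oxy}dimethylsilane F1. F1 is combined with methyl 3-methylbut-2-enoate in a Lewis-acid-promoted Diels–Alder reaction (AlBr3/AlMe3, CH2Cl2/PhMe, low temperature). Endo/exo control is not expected, so the epimer with the ester cis to the silyloxy group, methyl rac-(1R,3S,6S)-3-bromo-6-(tert-butyldimethylsilyloxy)-2,2,6-trimethylcyclohex-4-ene-1-carboxylate F2, is separated. It is reduced with diimide to methyl rac-(1R,3S,6S)-3-bromo-6-(tert-butyldimethylsilyloxy)-2,2,6-trimethylcyclohexane-1-carboxylate F3, then with iBu2AlH at −78 °C to rac-(1R,3S,6S)-3-bromo-6-(tert-butyldimethylsilyloxy)-2,2,6-trimethylcyclohexane-1-carbaldehyde F4. Wittig alkoxymethylenation gives tert-butyl{[rac-(1S,2R,4S)-4-bromo-2-(2-methoxyethenyl)-1,3,3-trimethylcyclohexyl]oxy}dimethylsilane F5, and aqueous HF in MeCN then gives 13.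

2. Step 10 (Proposed new method). The hindered tertiary alcohol may fail to enter the boron-mediated delivery, so that the π-allyl intermediate is consumed by linear 1,4-addition or oligomerisation, or catalyst control at the new carbinol carbon may be weak. Fallback (known chemistry, stereochemistry taken from a resolved epoxide instead of the catalyst), setting out from 14 and 16 and returning at 17: hydrolytic kinetic resolution of 16 with water (0.55 equiv) and the acetate of the trivalent cobalt salen complex, (salen)Co(OAc), leaves (S)-2-(prop-1-en-2-yl)oxirane F6. BF3·OEt2 (CH2Cl2, −78 °C) then promotes opening of F6 by 14 at the allylic carbon with inversion, and the two diastereomers are separated as before to give 17.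

3. Step 6. Under the basic ylide the very hindered aldehyde may enolise and expel the β-silyloxy group, or HBr may be lost by E2, instead of carbonyl addition. Fallback (vinyl addition and reductive deoxygenation instead of homologation and methylenation), setting out from 10 and returning at 14: CH2=CHMgBr (excess, THF, −78 °C) opens the hemiacetal and adds to give di-tert-butyl{[rac-(1S,2S,4S)-4-bromo-2-(1-hydroxyprop-2-en-1-yl)-1,3,3-trimethylcyclohexyl]oxy}silanol F7. HF·pyridine removes silicon to give rac-(1S,2S,4S)-4-bromo-2-(1-hydroxyprop-2-en-1-yl)-1,3,3-trimethylcyclohexan-1-ol F8. ClCO2Me/pyridine acylates only the secondary allylic hydroxyl to give methyl 1-[rac-(1S,3S,6S)-3-bromo-6-hydroxy-2,2,6-trimethylcyclohexyl]prop-2-en-1-yl carbonate F9. Palladium-catalysed formate reduction (Pd(OAc)2, PBu3, HCO2NH4, dioxane), which delivers hydride to the more substituted allyl terminus, gives the terminal alkene 14.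

**Further compounds**

F1 | step 3 | tert-butyl{[(2Z,4E)-5-bromopenta-2,4-dien-2-yl]oxy}dimethylsilane | CC(C)(C)[Si](C)(C)O/C(C)=C\C=C\Br
F2 | step 3 | methyl rac-(1R,3S,6S)-3-bromo-6-(tert-butyldimethylsilyloxy)-2,2,6-trimethylcyclohex-4-ene-1-carboxylate | COC(=O)[C@@H]1C(C)(C)[C@@H](Br)C=C[C@]1(C)O[Si](C)(C)C(C)(C)C
F3 | step 3 | methyl rac-(1R,3S,6S)-3-bromo-6-(tert-butyldimethylsilyloxy)-2,2,6-trimethylcyclohexane-1-carboxylate | COC(=O)[C@@H]1C(C)(C)[C@@H](Br)CC[C@]1(C)O[Si](C)(C)C(C)(C)C
F4 | step 3 | rac-(1R,3S,6S)-3-bromo-6-(tert-butyldimethylsilyloxy)-2,2,6-trimethylcyclohexane-1-carbaldehyde | O=C[C@@H]1C(C)(C)[C@@H](Br)CC[C@]1(C)O[Si](C)(C)C(C)(C)C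
F5 | step 3 | tert-butyl{[rac-(1S,2R,4S)-4-bromo-2-(2-methoxyethenyl)-1,3,3-trimethylcyclohexyl]oxy}dimethylsilane | COC=C[C@@H]1C(C)(C)[C@@H](Br)CC[C@]1(C)O[Si](C)(C)C(C)(C)C
F6 | step 10 | (S)-2-(prop-1-en-2-yl)oxirane | C=C(C)[C@H]1CO1
F7 | step 6 | di-tert-butyl{[rac-(1S,2S,4S)-4-bromo-2-(1-hydroxyprop-2-en-1-yl)-1,3,3-trimethylcyclohexyl]oxy}silanol | C=CC(O)[C@@H]1C(C)(C)[C@@H](Br)CC[C@]1(C)O[Si](O)(C(C)(C)C)C(C)(C)C
F8 | step 6 | rac-(1S,2S,4S)-4-bromo-2-(1-hydroxyprop-2-en-1-yl)-1,3,3-trimethylcyclohexan-1-ol | C=CC(O)[C@@H]1C(C)(C)[C@@H](Br)CC[C@]1(C)O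
F9 | step 6 | methyl 1-[rac-(1S,3S,6S)-3-bromo-6-hydroxy-2,2,6-trimethylcyclohexyl]prop-2-en-1-yl carbonate | COC(=O)OC(C=C)[C@@H]1C(C)(C)[C@@H](Br)CC[C@]1(C)O
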